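The data were generated by integration from invented constants; the scatter is artificial.

Read the slope before you integrate anything.

the same everywhere: gas phase 51 mM (held)

| run | solid substrate | remark | time |
|---|---|---|---|
| east | 0.10 M | run made earlier |  |
| south | 0.15 M | run made earlier |  |
| flask | 0.20 M |  | 6.0 h |

- east (time / h: target / %): 0.500: 13.3; 0.833: 25.6; 1.50: 50.0; 3.00: 88.6; 6.00: 88.2
- south (time / h: target / %): 0.500: 9.0; 1.50: 33.1; 3.00: 68.3; 4.00: 88.4; 6.00: 89.5

(readings scatter by 0.3 percentage points)

- as a solid, counted per litre of solution: solid substrate
- the numbers in the tables scatter by 0.3 percentage points (one standard deviation)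
- at the start none of the gas phase is in solution
- at the start none of the solid substrate is in solution

1. amount of target at 6.0 h, in percent of the solid substrate charged
2. concentration of dissolved gas in solution at 6.0 h, in percent of saturation

In the east run the target rises at r = 36.6 mM/h. The south run, with a larger charge, rises at 36.2 mM/h, so the rate reads as zero order in the charge. Both runs then stop rising.

Follow one molecule of the charge: its chance of ending as target is the plateau f = 88.9%, read at the last point of each run. Two times therefore matter, the time allowed and the time the supply needs. The second is T = τ + f·c/r, with c the charge and τ = 0.133 h the lag read from the east line. If r holds for the flask, it gives 4.99 h, and this finishing time T is 0.832 of the 6.0 h allowed. Because T comes first, I commit to f as the yield of the flask. The dissolved gas in the flask then has 1.01 h to climb, and I expect it close to saturation, though no reading shows it.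

The forecast gives 88.7% (86.5% to 89.8%) and 99.5% (92% to 100%), holding that “the run should just finish before 6 h”.

The flask gives 89.3% of target and dissolved gas at 96.0% of saturation.

    starting material → side product (k = 5.42 × 10⁻⁴ /s)
    gas phase ⇌ dissolved gas, rate k2*(csat - [dissolved gas]) (kL = 6.43 × 10⁻⁴ /s)
    starting material + dissolved gas → target (k = 0.141 /M/s)
    solid substrate ⇌ starting material, rate k4*(cs4 - [starting material]) while solid is left; crystals form when [starting material] > cs4 (solubility = 0.170 M, k = 6.53 × 10⁻⁵ /s)

In the flask, solid substrate, solid and dissolved, falls below 2% of its charge at 5.02 h, earlier than the 6.0 h and beside my T of 4.99 h, and at 6.00 h it stands at 0% with target at 89.3% and side product at 10.7%. In the neighbouring flask with 0.34 M, T comes to 8.39 h, later than 6.0 h, so r(t − τ)/c at t = 6.0 h gives 63.2%, and that flask holds 61.8% of target with 31% of its charged solid substrate still there, solid or dissolved.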